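The numbers are invented; the result is computed.

The slowness in this flask sits at the start: the starting material gives the intermediate with a half-life of 1.6 s, while capture by the second nucleophile alone, at its charged concentration, gives the intermediate a half-life of 0.20 s. So the intermediate lasts a shorter time than the starting material, and what you must reckon is how it divides among its exits.

starting material 0.0020 M; first nucleophile 1.80 equiv; second nucleophile 5.00 equiv; time 80 s

- at 80 s, what has stopped the reaction, if anything has (the first nucleophile has run out first / it is still moving / forward and back rates have come level / all of the starting material has reacted)
- share of the starting material used up at 80 s
- target at 80 s, in percent of the starting material charged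
- solvolysis product at 80 s, in percent of the starting material charged

- where a step has two of a species, its rate is k times that concentration squared, and two are used at each turn
- the reaction counts as stopped when no species that holds the starting material changes by six tenths of a point or more over the second half of the time
- run time (flask): 80 s

    2 second nucleophile → homo dimer (k1 = 46 M⁻¹ s⁻¹)
    first nucleophile → decomposition product (k2 = 2.8 × 10⁻⁴ s⁻¹)
    second nucleophile + intermediate → other capture product (k3 = 340 M⁻¹ s⁻¹)
    first nucleophile + intermediate → target (k4 = 1200 M⁻¹ s⁻¹)
    intermediate → solvolysis product (k5 = 4.4 s⁻¹)
    starting material → intermediate (k6 = 0.43 s⁻¹)

Set the exits of the intermediate side by side, each as a pseudo-first-order rate constant at the charge: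

- to target, capture constant times c(first nucleophile): 4.32 s⁻¹
- to solvolysis product: 4.4 s⁻¹
- to other capture product, capture constant times c(second nucleophile): 3.40 s⁻¹

Read the first row against the second: their ratio is 0.982. This is the selectivity factor S, target made per solvolysis product, the target capture constant times c(first nucleophile) over the solvolysis constant.

The last row looks large, but by dimerisation c(second nucleophile) first halves in 1.09 s, which is shorter than the half-life of the starting material. It also drops out of S, since the first two rows share one denominator.

The first row sinks as the run goes: each turn of capture uses one first nucleophile, and this is the correction. Without the last row, the target share is 49.5%, and I take half of that as missing on average from c(first nucleophile). So S falls to 0.847. The run holds 49.6 half-lives of the starting material, so I commit to a finished flask with that ratio. My reckoning stops there, without separate yields.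

The forecast says all of the starting material has reacted, with conversion 100%, target 39.7% and solvolysis product 45.2%, a ratio of 0.878, slightly above mine. Its grounds: “The short-lived intermediate splits between the first nucleophile and solvolysis at similar rates”.

The simulation gives all of the starting material has reacted, with conversion 100%, target 39.9% and solvolysis product 46.0%.

In this flask, target stands to solvolysis product at 0.867, against the 0.847 reckoned, so solvolysis took somewhat more of the intermediate than the first nucleophile did. The neighbouring flask charged at 0.0050 M of starting material, with the equivalents held, starts from S of 2.45, which the same correction brings to 1.97, and it ends with 58.2% target against 28.7% solvolysis product, a ratio of 2.03.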